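Readings and results were generated by integration with made-up constants.

L leaves slowly, so take its clock first.

| flask | L | X | Q | E | remark | time |
|---|---|---|---|---|---|---|
| alder | 0.20 M | 0.18 M | 24 mM | 6.2 mM | run made earlier |  |
| elm | 0.20 M | 0.75 M | 24 mM | 6.2 mM | run made earlier |  |
| eta | 0.20 M | 0.320 M | 24 mM | 6.2 mM |  | 2.5 h |
| epsilon | 0.20 M | 0.640 M | 24 mM | 6.2 mM |  | 2.5 h |
| gamma | 0.20 M | 0.160 M | 24 mM | 6.2 mM |  | 2.5 h |

| run | time / min | G / % | Z / % | L / % |
|---|---|---|---|---|
| alder | 6.00 | 0 | 2.5 | 99.0 |
| alder | 20.0 | 0 | 7.2 | 94.0 |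
| alder | 40.0 | 1.0 | 12.2 | 86.5 |
| alder | 50.0 | 1.1 | 13.9 | 83.5 |
| alder | 80.0 | 3.5 | 20.4 | 74.9 |
| elm | 6.00 | 0.4 | 2.0 | 97.5 |
| elm | 20.0 | 0.8 | 7.3 | 93.8 |
| elm | 40.0 | 1.3 | 11.2 | 86.7 |
| elm | 50.0 | 2.4 | 13.9 | 82.8 |
| elm | 80.0 | 6.3 | 18.7 | 74.3 |

(scatter of a reading: 0.5 percentage points)

- which of these there is most of at the end, counted by the L in it, eta (G / L / Z)
- which of these there is most of at the end, counted by the L in it, epsilon (G / L / Z)
- which of these there is most of at the end, counted by the L in it, gamma (G / L / Z)
- how much there is at the end of the one of these that leads, in percent of the L charged: eta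
- how much there is at the end of the one of these that leads, in percent of the L charged: epsilon
- how much there is at the end of the one of these that leads, in percent of the L charged: gamma



Read the last line of each run. At 80.0 min, alder holds 74.9% of its L and elm 74.3%, with cX at 0.18 M and 0.75 M. The gap is 0.6 percentage points against a scatter of 0.5 points, so treat L as blind to X over that span. But cX in gamma starts lower than in alder, at 0.160 M, so gamma stands a small step outside the runs.

cQ matches in the runs and the new flasks, so commit to a first-order curve, which the readings don't prove. Define the L clock, the pseudo-first-order constant of L's loss, from the mean of those two readings: 0.220 h⁻¹.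

My reckoning puts L at 57.7% after 2.5 h in eta, epsilon and gamma. Now find the crossing. Whatever is not L shares the remainder, so L must lead while more than half of it stays. The clock gives a half-life of 3.15 h, longer than 2.5 h, so my reckoning has L leading in eta, epsilon and gamma.

The forecast also names L in eta, L in epsilon and L in gamma. It gives 55.5% (50% to 60%) for eta, 55.5% (50% to 60%) for epsilon and 55.5% (50% to 61%) for gamma. Its ground: “Alder and elm lose L at the same rate although X differs fourfold”. Its figure stands lower than mine.

The flasks give L leading, with 58.3% in eta, 58.3% in epsilon and 58.3% in gamma, so the forecast stands within its margins.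

    L + Q → Q + Z (k = 0.00250 M⁻¹ s⁻¹)
    E + Z ⇌ D (K = 49.0 M⁻¹, k = 0.0220 M⁻¹ s⁻¹)
    X + D → E + G (k = 0.00760 M⁻¹ s⁻¹)

Gamma has not come to rest at 2.5 h. Run the clock to 25.0 h: it gives 0.409% of L, and the flask holds 0.452%. Over that stretch G climbs from 9.33% to 73.8%, past Z at 23.7%, while X falls to 7.77% of its own charge. Eta at that time holds G at 98.3% of the L charged and X at 38.6% of its own charge.

A later reading turns the forecast's answer wrong in gamma. Take gamma at 6.0 h, beyond the half-life: the clock gives 26.7%, so L's lead has lost its guarantee. The computed flask holds L 27.4%, Z 41.9% and G 28.9%, and Z leads.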